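## The problem

Target 25 is a cyclohexane in which all six ring carbons are stereogenic, (1S,2R,3S,4R,5R,6S). C1 is a quaternary oxirane carbon carrying the benzoyloxymethyl carbon C7, C6 is the oxirane CH, C2 and C3 carry acetates, and C4 and C5 carry free hydroxyls. The four oxygens on C2–C5 are mutually trans, which is the L-ido pattern of a hexitol, so these four centres can be taken from the chiral pool. The two remaining centres lie in the oxirane, whose oxygen is cis to O2 and trans to O5, so a free C2 hydroxyl can deliver it to a C1=C6 alkene. The skeleton asks only for closure of one carbocycle and attachment of the single branch carbon C7 to C1. The acylation pattern is the harder part: five oxygens must end as one primary benzoate, two adjacent secondary acetates and a free trans-diol, and O3 and O4 differ only through their neighbours. Esters beside free hydroxyls can migrate, and an oxirane with a trans hydroxyl on the next carbon can migrate or open, so strong base, hot acid and nucleophiles are excluded at the end and the esters and oxirane must be made late. The feature that opens the route is that C1 and C6 are the only ring carbons without a hexitol oxygen, are at alkene level once the oxirane is removed, and correspond to the two ends of the hexitol chain. They can be tied through a sulfur atom that is later excised, and while that sulfur is a sulfone C1 is acidic enough to take up C7.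

## Retrosynthesis

**25 ⇒ 23 (through 24).** The last bonds made are the O3–acetyl bond and the O5–H bond. Cutting the O3 acetate leaves diol 23, where O3–H has an acetate neighbour and O4–H a silyl ether neighbour. This is the one point at which two oxygens that started as a symmetry-related pair must be told apart, and the forward step has to acylate O3 only. The silyl ether of 24 is then removed by fluoride without base, because a C5 alkoxide trans to the oxirane could shift it.

**23 ⇒ 20 (through 22 and 21).** The benzyl ethers on O3 and O4 are restored, the O2 acetate is removed, and the C1–O and C6–O bonds of the oxirane are cut to give allylic alcohol 20. This is preferred to a halohydrin or a nucleophilic closure because the free O2–H sits on the face the oxygen must occupy, and the only other allylic oxygen, O5, is on the opposite face and silylated. Hydrogen-bond delivery and steric shielding therefore point the same way. Hydrogenolysis of the benzyl ethers is placed after the alkene has been consumed. The forward steps need a syn-selective epoxidation of an electron-poor trisubstituted alkene and an oxirane that survives acetylation and hydrogenolysis.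

**20 ⇒ 18 (through 19).** Removing the benzoate and tying O7 to O2 as an isopropylidene acetal gives bicyclic alkene 18. The acetal is what separates O2 from O5, since only O2 has the primary O7 three atoms away; a selective silylation of a free 2,5-diol would rest on a small steric difference. Compound 18 has no ester and no oxirane and only base-stable protecting groups. The forward steps need acetal hydrolysis that spares an allylic silyl ether and benzoylation of a primary over a secondary alcohol.

**18 ⇒ 15 (key cut, through 17 and 16).** The C1=C6 bond is disconnected by inserting SO2 between the two carbons, which gives thiepane 1,1-dioxide 15. A metathesis would need a diene with a separately built 1,1-disubstituted terminus, and an aldol-type C1–C2 closure would create C2 in the ring-forming step. Sulfur insertion maps the ring directly onto C1–C6 of a hexitol and forms no stereocentre. The precursor has no carbocycle and no alkene, its C1 configuration is irrelevant, and it is one C–C bond away from a C2-symmetric sulfone. The forward reaction must halogenate α to the sulfone, close the episulfone and lose SO2 faster than any β-oxygen is eliminated.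

**15 ⇒ 10 + 11 (through 14, 13 and 12).** The silyl ether and acetonide are removed and the C1–C7 bond is cut, so triol 13 is the adduct of formaldehyde 11 with the α-carbanion of sulfone diol 10. Because 10 is C2-symmetric its two α-methylenes are equivalent and no regiochemical question arises. The carbanion is generated on the free diol as polyanion 12 and not on a diether. The β-oxygens are then lithium alkoxides that cannot leave, which closes the E1cB pathway that threatens β-alkoxy sulfonyl carbanions. Formaldehyde also supplies the free O7–H that the acetonide needs. The forward reaction must add at carbon and be quenched cold, and afterwards only O7/O2 can form a cyclic acetal.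

**10 ⇒ 7 (through 9 and 8).** The sulfone oxygens are removed and both C–S bonds are cut, leading to bis-epoxide 7 and a sulfide source. The bis-epoxide releases the C2 and C5 hydroxyls in the same operation that closes the ring, so no extra protection is needed. The forward reaction needs attack at both primary carbons, the second as a 7-endo closure by thiolate 8.

**7 ⇒ 1 (through 6, 5, 4, 3 and 2).** The C2–O and C5–O oxirane bonds are cut with inversion, giving the D-manno dimesylate 5, made from tetrol 3, its precursor 2 and the commercial diacetonide 1. The double inversion turns the inexpensive D-mannitol configuration into the all-trans L-ido array. The forward steps need primary-selective silylation, mesylation, and a one-flask desilylation and closure through 6.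

## Roads not taken

**Alternative 1:** The cut is the C2–O bond, traced to the achiral dienone A1. In the forward step a boronic acid hemiester of the tertiary hydroxyl is delivered to one enantiotopic enone arm under a bifunctional amine–thiourea catalyst, giving the cis-fused boronate A2.
- Merits: C7 and its benzoate are present from the start, and C1 and C2 are set cis, as 25 requires, catalytically from a flat precursor in one step.
- Weak points: C3–C6 must then be built one at a time on a base-sensitive β-oxygenated enone that can revert by retro-oxa-Michael reaction or aromatise. This means oxygenation at C3 trans to O2, carbonyl reduction at C4, oxidation of C5=C6, and closure of the oxirane from O1 onto C6 with inversion. The enantiomeric purity also depends on how the catalyst treats this particular substituent.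
- Comparison: this road is shorter in protecting-group operations and is catalytic. The chosen plan sets against it four carbinol centres of fixed absolute configuration from a hexitol, with only the two oxirane centres made late under one directing effect.

**Alternative 2:** The cut is C1–O and C4–O, traced to diene A3. Photosensitised singlet oxygen adds across C1 and C4 in a [4+2] reaction to give the endoperoxide A4.
- Merits: two C–O bonds form at once and cis across the ring, which is exactly the relation between the oxirane oxygen and O4 in 25. Molecular oxygen is the reagent, and the bulky C3 silyl ether should steer it to the correct face.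
- Weak points: A3 is a 1-substituted cyclohexa-1,3-diene trans-diol monoether that must be made enantiopure and can aromatise by elimination. The O–O bridge must then be converted into the C1–C6 oxirane and the trans C4/C5 diol, which needs a regio- and stereoselective opening at C5 beside a second oxirane. The O2/O3 diacetate still needs its own protecting-group steps.
- Comparison: from A3 this road is probably shorter and more atom-economical. The chosen plan sets against it the absence of a labile diene and of any choice between two oxiranes, and a starting material that already carries the four ring oxygens.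

**Alternative 3:** The cut is C1–C2, traced to the enoate aldehyde A5, a pentose chain extended by a two-carbon Wittig unit. A nucleophilic phosphine or amine catalyst closes the ring in an intramolecular Morita–Baylis–Hillman reaction to give the cyclohexene ester A6.
- Merits: all seven carbons sit in one chain. Because the chain is unsymmetrical, O3 carries a different ether from O4 and O5 from the outset, and O2 is the newly formed free hydroxyl. This settles by construction the O3/O4 distinction that costs the chosen route its least secure step.
- Weak points: C2 is created in the ring closure, and its configuration relative to O3 is not assured. The α-alkoxy aldehyde can epimerise under the catalyst, β-substituted enoates are slow acceptors, and the zwitterionic enolate can expel the γ-alkoxy group. The ester still has to be reduced to the C7 alcohol.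
- Comparison: on protecting-group logic this road is better. The chosen plan sets against it a ring closure that forms no stereocentre and can epimerise none, in a reaction class already established for hexitol-derived thiepane dioxides.

Key step: step 11

Remark: locants C1–C7 are those of 25 (C1 quaternary oxirane carbon, C7 its CH2O carbon, C2 next to C1, C6 the oxirane CH); compounds before step 8 keep carbohydrate or thiepane locants.

Remark: compounds 13–17 are carried as epimer mixtures at C1 (16 also at C6), because C1 becomes trigonal in step 11; these centres are left undefined in the SMILES.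

Step 1
Reactants: 1 1,2:5,6-di-O-isopropylidene-D-mannitol
Product: 2 3,4-di-O-benzyl-1,2:5,6-di-O-isopropylidene-D-mannitol
Conditions: NaH, BnBr, Bu4NI (cat.), DMF, 0 °C to rt
Reagents that add atoms: benzyl bromide, BrCc1ccccc1
Why: Williamson etherification of the two homotopic secondary hydroxyls; no stereocentre is touched.

Step 2
Reactants: 2 3,4-di-O-benzyl-1,2:5,6-di-O-isopropylidene-D-mannitol
Product: 3 3,4-di-O-benzyl-D-mannitol
Conditions: AcOH–H2O (7:3), 45 °C
Reagents that add atoms: none
Why: Acid-catalysed hydrolysis of the two terminal isopropylidene acetals; benzyl ethers are inert.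

Step 3
Reactants: 3 3,4-di-O-benzyl-D-mannitol
Product: 4 3,4-di-O-benzyl-1,6-bis-O-(tert-butyldimethylsilyl)-D-mannitol
Conditions: TBSCl (2.1 equiv), imidazole, DMF, 0 °C
Reagents that add atoms: tert-butyldimethylsilyl chloride, CC(C)(C)[Si](C)(C)Cl
Why: Selective silylation of the primary over the secondary hydroxyls of a tetrol, controlled by the bulk of the silyl chloride.

Step 4
Reactants: 4 3,4-di-O-benzyl-1,6-bis-O-(tert-butyldimethylsilyl)-D-mannitol
Product: 5 3,4-di-O-benzyl-1,6-bis-O-(tert-butyldimethylsilyl)-2,5-di-O-mesyl-D-mannitol
Conditions: MsCl, Et3N, CH2Cl2, 0 °C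
Reagents that add atoms: methanesulfonyl chloride, CS(=O)(=O)Cl
Why: Sulfonylation of the two remaining secondary hydroxyls with retention, turning C2 and C5 into leaving-group carbons.

Step 5
Reactants: 5 3,4-di-O-benzyl-1,6-bis-O-(tert-butyldimethylsilyl)-2,5-di-O-mesyl-D-mannitol
Product: 7 1,2:5,6-dianhydro-3,4-di-O-benzyl-L-iditol, via 2,5-di-O-mesyl diol 6 (not isolated)
Conditions: conc. HCl, MeOH, rt; then aq. NaOH, 0 °C to rt
Reagents that add atoms: none
Why: Acidic methanolysis frees O1 and O6, and base then closes both oxiranes by intramolecular Williamson (3-exo-tet) displacement of mesylate. The displacement inverts C2 and C5 (D-manno to L-ido), which sets the all-trans array of C2–C5.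

Step 6
Reactants: 7 1,2:5,6-dianhydro-3,4-di-O-benzyl-L-iditol
Product: 9 (3R,4R,5R,6R)-4,5-bis(benzyloxy)thiepane-3,6-diol, via epoxy thiolate 8 (not isolated)
Conditions: Na2S·9H2O, EtOH, reflux
Reagents that add atoms: sodium sulfide, [Na+].[Na+].[S-2]
Why: Double nucleophilic epoxide opening: sulfide attacks one primary carbon and thiolate 8 opens the second oxirane at its primary carbon (7-endo-tet), the regiochemistry established for sulfur with hexitol bis-epoxides. The four stereocentres are not involved.

Step 7
Reactants: 9 (3R,4R,5R,6R)-4,5-bis(benzyloxy)thiepane-3,6-diol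
Product: 10 (3R,4R,5R,6R)-4,5-bis(benzyloxy)-3,6-dihydroxythiepane 1,1-dioxide
Conditions: mCPBA (2.3 equiv), NaHCO3, CH2Cl2, 0 °C to rt
Reagents that add atoms: 3-chloroperbenzoic acid, O=C(OO)c1cccc(Cl)c1
Why: Peracid oxidation of the sulfide to the sulfone; hydroxyls and benzyl ethers are unaffected.

Step 8
Reactants: 10 (3R,4R,5R,6R)-4,5-bis(benzyloxy)-3,6-dihydroxythiepane 1,1-dioxide; 11 formaldehyde (monomeric, from cracking commercial paraformaldehyde)
Product: 13 (2RS,3R,4R,5R,6R)-4,5-bis(benzyloxy)-3,6-dihydroxy-2-(hydroxymethyl)thiepane 1,1-dioxide, via trilithio derivative 12 (not isolated)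
Conditions: n-BuLi (3.2 equiv), THF–DMPU, −78 to −50 °C; CH2O (gas), −78 °C; AcOH, −78 °C
Reagents that add atoms: none
Why: Aldol-type hydroxymethylation of a sulfonyl carbanion generated as the β-oxido polyanion 12, following the known dianion chemistry of β-hydroxy sulfones. The lithium alkoxides cannot act as leaving groups, so E1cB elimination is shut off, and the C2 symmetry of 10 makes the two α-methylenes equivalent. The new C1 centre forms as an epimer mixture, which does not matter because C1 becomes trigonal in step 11.

Step 9
Reactants: 13 (2RS,3R,4R,5R,6R)-4,5-bis(benzyloxy)-3,6-dihydroxy-2-(hydroxymethyl)thiepane 1,1-dioxide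
Product: 14 2,7-O-isopropylidene acetal of 13 (1,3-dioxane fused at C1–C2; O5–H free)
Conditions: 2,2-dimethoxypropane, PPTS (cat.), acetone, rt
Reagents that add atoms: 2,2-dimethoxypropane, COC(C)(C)OC
Why: Acid-catalysed acetalisation under thermodynamic control. Only O7 and O2 can close a ring, because O5–H has a benzyl ether and a methylene as neighbours, so this step distinguishes O2 from O5.

Step 10
Reactants: 14 2,7-O-isopropylidene acetal of 13
Product: 15 5-O-tert-butyldimethylsilyl ether of 14 (Ramberg–Bäcklund precursor)
Conditions: TBSOTf, 2,6-lutidine, CH2Cl2, 0 °C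
Reagents that add atoms: tert-butyldimethylsilyl triflate, CC(C)(C)[Si](C)(C)OS(=O)(=O)C(F)(F)F
Why: Silylation of the one free secondary hydroxyl with a silyl triflate, with lutidine buffering to preserve the acetonide. The TBS ether later blocks the face of C6 opposite to O2 and shields O4.

Step 11
Reactants: 15 5-O-tert-butyldimethylsilyl ether of 14
Product: 18 3,4-di-O-benzyl-5-O-(tert-butyldimethylsilyl)-2,7-O-isopropylidene-1-(hydroxymethyl)cyclohex-1(6)-ene-2,3,4,5-tetrol, via α-bromo sulfone 16 (not isolated), via episulfone 17 (not isolated)
Conditions: KOH/Al2O3, CBr2F2, t-BuOH–CH2Cl2, 0 °C to rt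
Reagents that add atoms: none
Why: One-flask halogenative Ramberg–Bäcklund reaction. KOH on alumina deprotonates the unhindered α-methylene C6 and the carbanion takes bromine from CBr2F2 to give 16; deprotonation at C1 then displaces bromide in a 1,3-elimination to episulfone 17, which loses SO2 cheletropically and leaves C1=C6. The closest known reactions are the same contraction of hexitol-derived thiepane 1,1-dioxides to cyclohexene tetrol ethers and of β-oxygenated glycosyl sulfones carrying benzyl, silyl or isopropylidene groups to exo-glycals. The carbocycle is closed by the 3-exo-tet attack of C1 on C6 and becomes six-membered when sulfur leaves, so the thiepane fixes the ring size and the alkene can only be cis. No stereocentre is formed and C2–C5 are not acidic, so they pass unchanged; C1 is destroyed, which is why both epimers of 15 converge and why it does not matter which α-carbon is halogenated. The selectivity needed is 1,3-elimination over E1cB loss of a β-oxygen, namely the C5 silyloxy group from a C6 carbanion or the acetal oxygens O2 and O7 from a C1 carbanion. It is favoured because bromine transfer and the intramolecular displacement are fast on the solid base at 0 °C, the β-leaving groups are poor and two of them are held in the dioxane ring, and t-BuOH keeps the standing carbanion concentration low. Difluorocarbene released from the reagent is taken up by the alcohol and hydroxide and should not add to the electron-poor trisubstituted alkene.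

Step 12
Reactants: 18 3,4-di-O-benzyl-5-O-(tert-butyldimethylsilyl)-2,7-O-isopropylidene-1-(hydroxymethyl)cyclohex-1(6)-ene-2,3,4,5-tetrol
Product: 19 3,4-di-O-benzyl-5-O-(tert-butyldimethylsilyl)-1-(hydroxymethyl)cyclohex-1(6)-ene-2,3,4,5-tetrol (O7–H and O2–H free)
Conditions: AcOH–THF–H2O (3:1:1), rt to 40 °C
Reagents that add atoms: none
Why: Mild acid hydrolysis of the 1,3-dioxane acetonide; the secondary TBS ether and the benzyl ethers survive aqueous acetic acid at this temperature.

Step 13
Reactants: 19 3,4-di-O-benzyl-5-O-(tert-butyldimethylsilyl)-1-(hydroxymethyl)cyclohex-1(6)-ene-2,3,4,5-tetrol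
Product: 20 7-O-benzoate of 19 (O2–H free)
Conditions: BzCl (1.05 equiv), pyridine, CH2Cl2, −30 °C
Reagents that add atoms: benzoyl chloride, O=C(Cl)c1ccccc1
Why: Selective acylation of the primary allylic hydroxyl over the hindered secondary C2 hydroxyl at low temperature.

Step 14
Reactants: 20 7-O-benzoate of 19
Product: 21 1,6-epoxide of 20 (oxirane oxygen cis to O2–H and trans to the C5 silyl ether)
Conditions: mCPBA, NaHCO3, CH2Cl2, 0 °C to rt
Reagents that add atoms: 3-chloroperbenzoic acid, O=C(OO)c1cccc(Cl)c1
Why: Hydroxyl-directed Prilezhaev epoxidation (Henbest effect). The pseudo-equatorial O2–H hydrogen-bonds the peracid and delivers oxygen to its own face, while the opposite face is blocked at C6 by the adjacent TBS ether, so C1 and C6 are set with the oxirane cis to O2 and trans to O5. Bicarbonate buffers the acid formed.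

Step 15
Reactants: 21 1,6-epoxide of 20
Product: 22 2-O-acetate of 21
Conditions: Ac2O, pyridine, DMAP (cat.), CH2Cl2, rt
Reagents that add atoms: acetic anhydride, CC(=O)OC(C)=O
Why: DMAP-catalysed acetylation of the only free hydroxyl; O2 is cis to the oxirane oxygen, so a Payne rearrangement is geometrically impossible.

Step 16
Reactants: 22 2-O-acetate of 21
Product: 23 3,4-diol obtained from 22 (2-O-acetyl; 7-O-benzoyl; 5-O-TBS; 1,6-epoxide)
Conditions: H2 (1 atm), Pd(OH)2/C, EtOAc, rt
Reagents that add atoms: none
Why: Hydrogenolysis of the two benzyl ethers; the aliphatic oxirane, the esters and the TBS ether are stable in neutral ethyl acetate, and no alkene remains.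

Step 17
Reactants: 23 3,4-diol obtained from 22
Product: 24 3-O-acetate of 23 (2,3-di-O-acetyl; O4–H free; 5-O-TBS)
Conditions: AcCl (1.1 equiv), 2,4,6-collidine, CH2Cl2, −78 to −40 °C
Reagents that add atoms: acetyl chloride, CC(Cl)=O
Why: Kinetically controlled regioselective acylation. O3–H has the small acetate at C2 as neighbour, whereas O4–H is shielded by the vicinal TBS ether at C5, and the 3-acetate is also the less crowded isomer should any acyl shift occur. A weak hindered base at low temperature suppresses migration and over-acylation.

Step 18
Reactants: 24 3-O-acetate of 23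
Product: 25 [(1S,2R,3S,4R,5R,6S)-2,3-diacetoxy-4,5-dihydroxy-7-oxabicyclo[4.1.0]heptan-1-yl]methyl benzoate
Conditions: HF·pyridine, pyridine, THF, 0 °C to rt
Reagents that add atoms: none
Why: Fluoride-mediated desilylation under non-basic conditions, which avoids acetyl migration and Payne-type oxirane migration through a C5 alkoxide. The oxirane is flanked by acyloxy-bearing carbons and is deactivated toward acid opening.

## Compound list

1 | 1,2:5,6-di-O-isopropylidene-D-mannitol | CC1(C)OC[C@@H](O1)[C@@H](O)[C@H](O)[C@H]1COC(C)(C)O1 | starting material
2 | 3,4-di-O-benzyl-1,2:5,6-di-O-isopropylidene-D-mannitol | CC1(C)OC[C@@H](O1)[C@@H](OCc1ccccc1)[C@H](OCc1ccccc1)[C@H]1COC(C)(C)O1 | intermediate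
3 | 3,4-di-O-benzyl-D-mannitol | OC[C@@H](O)[C@@H](OCc1ccccc1)[C@H](OCc1ccccc1)[C@H](O)CO | intermediate
4 | 3,4-di-O-benzyl-1,6-bis-O-(tert-butyldimethylsilyl)-D-mannitol | CC(C)(C)[Si](C)(C)OC[C@@H](O)[C@@H](OCc1ccccc1)[C@H](OCc1ccccc1)[C@H](O)CO[Si](C)(C)C(C)(C)C | intermediate
5 | 3,4-di-O-benzyl-1,6-bis-O-(tert-butyldimethylsilyl)-2,5-di-O-mesyl-D-mannitol | CC(C)(C)[Si](C)(C)OC[C@@H](OS(C)(=O)=O)[C@@H](OCc1ccccc1)[C@H](OCc1ccccc1)[C@H](OS(C)(=O)=O)CO[Si](C)(C)C(C)(C)C | intermediate
6 | 3,4-di-O-benzyl-2,5-di-O-mesyl-D-mannitol (not isolated) | OC[C@@H](OS(C)(=O)=O)[C@@H](OCc1ccccc1)[C@H](OCc1ccccc1)[C@H](OS(C)(=O)=O)CO | intermediate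
7 | 1,2:5,6-dianhydro-3,4-di-O-benzyl-L-iditol | C1O[C@@H]1[C@@H](OCc1ccccc1)[C@H](OCc1ccccc1)[C@@H]1CO1 | intermediate
8 | 5,6-anhydro-3,4-di-O-benzyl-1-thio-L-iditol, present as its sodium thiolate (not isolated) | SC[C@H](O)[C@@H](OCc1ccccc1)[C@H](OCc1ccccc1)[C@@H]1CO1 | intermediate
9 | (3R,4R,5R,6R)-4,5-bis(benzyloxy)thiepane-3,6-diol (L-ido) | S1C[C@H](O)[C@@H](OCc2ccccc2)[C@H](OCc2ccccc2)[C@@H](O)C1 | intermediate
10 | (3R,4R,5R,6R)-4,5-bis(benzyloxy)-3,6-dihydroxythiepane 1,1-dioxide | O=S1(=O)C[C@H](O)[C@@H](OCc2ccccc2)[C@H](OCc2ccccc2)[C@@H](O)C1 | intermediate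
11 | formaldehyde | C=O | starting material
12 | O,O,C-trilithio derivative of 10 (two lithium alkoxides and one α-lithio sulfone; not isolated) | [Li]C1[C@H](O[Li])[C@@H](OCc2ccccc2)[C@H](OCc2ccccc2)[C@@H](O[Li])CS1(=O)=O | intermediate
13 | (2RS,3R,4R,5R,6R)-4,5-bis(benzyloxy)-3,6-dihydroxy-2-(hydroxymethyl)thiepane 1,1-dioxide (epimers at the hydroxymethyl-bearing carbon, C1 of the target) | O=S1(=O)C(CO)[C@H](O)[C@@H](OCc2ccccc2)[C@H](OCc2ccccc2)[C@@H](O)C1 | intermediate
14 | 2,7-O-isopropylidene acetal of 13: 1,3-dioxane fused to the thiepane dioxide at C1–C2, O3 and O4 benzylated, O5–H free, C2–C5 configured as in 9 (C1 epimers) | O=S1(=O)C2COC(C)(C)O[C@@H]2[C@@H](OCc2ccccc2)[C@H](OCc2ccccc2)[C@@H](O)C1 | intermediate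
15 | 5-O-tert-butyldimethylsilyl ether of 14 (C1 epimers) | O=S1(=O)C2COC(C)(C)O[C@@H]2[C@@H](OCc2ccccc2)[C@H](OCc2ccccc2)[C@@H](O[Si](C)(C)C(C)(C)C)C1 | intermediate
16 | 6-bromo derivative of 15, bromine on the α-methylene carbon C6 (not isolated) | O=S1(=O)C2COC(C)(C)O[C@@H]2[C@@H](OCc2ccccc2)[C@H](OCc2ccccc2)[C@@H](O[Si](C)(C)C(C)(C)C)C1Br | intermediate
17 | episulfone from 16: C1 and C6 bonded and bridged by SO2 (7-thiabicyclo[4.1.0]heptane 7,7-dioxide core; not isolated) | CC1(C)OCC23[C@H](O1)[C@@H](OCc1ccccc1)[C@H](OCc1ccccc1)[C@@H](O[Si](C)(C)C(C)(C)C)C2S3(=O)=O | intermediate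
18 | 7,8-bis(benzyloxy)-6-(tert-butyldimethylsilyloxy)-2,2-dimethyl-6,7,8,8a-tetrahydro-4H-1,3-benzodioxine; in route locants the C1=C6 alkene with O7/O2 acetonide, 3,4-di-O-benzyl and 5-O-TBS, C2–C5 configured as in 25 (all trans) | CC1(C)OCC2=C[C@H](O[Si](C)(C)C(C)(C)C)[C@@H](OCc3ccccc3)[C@H](OCc3ccccc3)[C@H]2O1 | intermediate
19 | diol from 18: C1=C6 alkene with CH2OH on C1, O2–H free, 3,4-di-O-benzyl, 5-O-TBS, C2–C5 as in 25 | OCC1=C[C@H](O[Si](C)(C)C(C)(C)C)[C@@H](OCc2ccccc2)[C@H](OCc2ccccc2)[C@H]1O | intermediate
20 | 7-O-benzoate of 19 (O2–H free) | O=C(OCC1=C[C@H](O[Si](C)(C)C(C)(C)C)[C@@H](OCc2ccccc2)[C@H](OCc2ccccc2)[C@H]1O)c1ccccc1 | intermediate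
21 | 1,6-epoxide of 20, oxirane oxygen on the face of O2–H; C1–C6 configured as in 25 | C(c1ccccc1)O[C@H]1[C@H](OCc2ccccc2)[C@@H](O[Si](C)(C)C(C)(C)C)[C@@H]2O[C@]2(COC(=O)c2ccccc2)[C@@H]1O | intermediate
22 | 2-O-acetate of 21 | C(c1ccccc1)O[C@H]1[C@H](OCc2ccccc2)[C@@H](O[Si](C)(C)C(C)(C)C)[C@@H]2O[C@]2(COC(=O)c2ccccc2)[C@@H]1OC(C)=O | intermediate
23 | 3,4-diol from 22 (2-O-acetyl, 7-O-benzoyl, 5-O-TBS, 1,6-epoxide) | O[C@H]1[C@H](O)[C@@H](O[Si](C)(C)C(C)(C)C)[C@@H]2O[C@]2(COC(=O)c2ccccc2)[C@@H]1OC(C)=O | intermediate
24 | 3-O-acetate of 23 (2,3-di-O-acetyl, O4–H free, 5-O-TBS) | CC(=O)O[C@H]1[C@H](O)[C@@H](O[Si](C)(C)C(C)(C)C)[C@@H]2O[C@]2(COC(=O)c2ccccc2)[C@@H]1OC(C)=O | intermediate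
25 | [(1S,2R,3S,4R,5R,6S)-2,3-diacetoxy-4,5-dihydroxy-7-oxabicyclo[4.1.0]heptan-1-yl]methyl benzoate | CC(=O)O[C@H]1[C@H](O)[C@@H](O)[C@@H]2O[C@]2(COC(=O)c2ccccc2)[C@@H]1OC(C)=O | target

## Step count and least certain steps

Total step count: 18. Longest linear sequence: 18 steps from 1; the route is linear and formaldehyde 11 enters in step 8.

**Step 11 (key step).** The most likely failure is E1cB loss of a β-oxygen competing with the contraction. That would be the silyloxy group at C5 from a C6 carbanion, or ring-opening loss of an acetal oxygen from a C1 carbanion, when bromine transfer on the solid base is slow. The fallback separates halogenation from contraction. From 15, kinetic deprotonation of the α-methylene with LiN(SiMe3)2 in THF at −78 °C and chlorination with hexachloroethane should give the isolable α-chloro sulfone F1. KOt-Bu in THF at −78 to 0 °C would then effect the 1,3-elimination and SO2 loss, returning to 18.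

**Step 17.** The most likely failure is poor discrimination between O3–H and O4–H, or over-acylation to the triester, if the TBS ether shields O4 less than expected. The fallback replaces direct acylation by a silyl relay, in which the discriminating reagent is far more sensitive to hindrance. From 23, TESCl and imidazole at −78 °C should silylate the more accessible O3 to give the 3-O-triethylsilyl ether F2. TBSOTf and 2,6-lutidine would cap O4 as the 4,5-bis-O-TBS 3-O-TES ether F3. PPTS in MeOH at 0 °C would remove only the TES group to give the 3-alcohol F4, and Ac2O with pyridine and DMAP would give the 2,3-diacetate 4,5-bis-silyl ether F5. HF·pyridine would then release both silyl ethers and rejoin the route at 25.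

**Step 8.** The most likely failure is incomplete C-metalation or poor solubility of the dilithium dialkoxide, or loss of formaldehyde by retro-aldol cleavage on warming. The fallback uses a protected mono-anion. From 10, TESCl and imidazole in DMF should give the 3,6-bis-O-triethylsilyl sulfone F6. LiN(iPr)2 in THF at −78 °C followed by monomeric formaldehyde would give the hydroxymethylated bis-silyl ether F7, and HF·pyridine in THF would return to 13. This brings back some risk of β-elimination, which is why it is not the first choice.

**Step 14.** The most likely failure is slow epoxidation of the electron-poor trisubstituted alkene with erosion of facial selectivity, or acid opening of the product on prolonged exposure. The fallback moves the epoxidation one step earlier and uses metal–alkoxide delivery. From 19, VO(acac)2 (cat.) and t-BuOOH in CH2Cl2 should epoxidise the diol syn to the secondary allylic hydroxyl to give the epoxy diol F8. Benzoylation of its primary hydroxyl with BzCl and pyridine at −30 °C would rejoin the route at 21.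

## Further compounds

F1 | step 11 | 6-chloro analogue of 16 (α-chloro sulfone from 15; C1 and C6 epimers) | O=S1(=O)C2COC(C)(C)O[C@@H]2[C@@H](OCc2ccccc2)[C@H](OCc2ccccc2)[C@@H](O[Si](C)(C)C(C)(C)C)C1Cl
F2 | step 17 | 3-O-triethylsilyl ether of 23 | CC[Si](CC)(CC)O[C@H]1[C@H](O)[C@@H](O[Si](C)(C)C(C)(C)C)[C@@H]2O[C@]2(COC(=O)c2ccccc2)[C@@H]1OC(C)=O
F3 | step 17 | 3-O-triethylsilyl-4-O-tert-butyldimethylsilyl ether of 23 | CC[Si](CC)(CC)O[C@H]1[C@H](O[Si](C)(C)C(C)(C)C)[C@@H](O[Si](C)(C)C(C)(C)C)[C@@H]2O[C@]2(COC(=O)c2ccccc2)[C@@H]1OC(C)=O
F4 | step 17 | 4,5-bis-O-TBS 3-alcohol (2-O-acetyl, 7-O-benzoyl, 1,6-epoxide) | O[C@H]1[C@H](O[Si](C)(C)C(C)(C)C)[C@@H](O[Si](C)(C)C(C)(C)C)[C@@H]2O[C@]2(COC(=O)c2ccccc2)[C@@H]1OC(C)=O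
F5 | step 17 | 2,3-di-O-acetyl-4,5-bis-O-TBS derivative (7-O-benzoyl, 1,6-epoxide) | CC(=O)O[C@H]1[C@H](O[Si](C)(C)C(C)(C)C)[C@@H](O[Si](C)(C)C(C)(C)C)[C@@H]2O[C@]2(COC(=O)c2ccccc2)[C@@H]1OC(C)=O
F6 | step 8 | 3,6-bis-O-triethylsilyl ether of 10 | O=S1(=O)C[C@H](O[Si](CC)(CC)CC)[C@@H](OCc2ccccc2)[C@H](OCc2ccccc2)[C@@H](O[Si](CC)(CC)CC)C1
F7 | step 8 | 2-(hydroxymethyl) derivative of F6 (epimers at the new centre) | O=S1(=O)C(CO)[C@H](O[Si](CC)(CC)CC)[C@@H](OCc2ccccc2)[C@H](OCc2ccccc2)[C@@H](O[Si](CC)(CC)CC)C1
F8 | step 14 | 1,6-epoxide of diol 19 (oxirane cis to O2–H; O7–H free) | C(c1ccccc1)O[C@H]1[C@H](OCc2ccccc2)[C@@H](O[Si](C)(C)C(C)(C)C)[C@@H]2O[C@]2(CO)[C@@H]1O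
A1 | alternative 1 | 4-hydroxy-4-(benzoyloxymethyl)cyclohexa-2,5-dien-1-one | O=C1C=CC(O)(COC(=O)c2ccccc2)C=C1
A2 | alternative 1 | cis-fused phenylboronate of the C1,C2-diol enone | O1B(c2ccccc2)O[C@@H]2CC(=O)C=C[C@]12COC(=O)c1ccccc1
A3 | alternative 2 | cyclohexa-1,3-diene with C2 hydroxyl, C3 silyl ether and C7 benzoate | O=C(OCC1=CC=C[C@H](O[Si](C)(C)C(C)(C)C)[C@H]1O)c1ccccc1
A4 | alternative 2 | C1,C4-endoperoxide with C2 hydroxyl, C3 silyl ether and C7 benzoate | O1O[C@]2(COC(=O)c3ccccc3)[C@H](O)[C@@H](O[Si](C)(C)C(C)(C)C)[C@H]1C=C2
A5 | alternative 3 | ethyl (E)-4,5-bis(benzyloxy)-6-(4-methoxybenzyloxy)-7-oxohept-2-enoate | CCOC(=O)/C=C/[C@H](OCc1ccccc1)[C@@H](OCc1ccccc1)[C@H](OCc1ccc(OC)cc1)C=O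
A6 | alternative 3 | ethyl cyclohexene-1-carboxylate with C2 hydroxyl, C3 PMB ether and C4/C5 benzyl ethers | CCOC(=O)C1=C[C@H](OCc2ccccc2)[C@@H](OCc2ccccc2)[C@H](OCc2ccc(OC)cc2)[C@H]1O
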